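**Retrosynthetic overview**
- No ring is built: all six rings are bought intact, rings A, B and C of (2S)-naringenin (carrying the only stereocenter) and the three rings of apigenin.
- Key disconnection: the biaryl bond C3' (naringenin ring B) to C6'' (apigenin ring A), made from two C–H bonds by anodic dehydrogenative phenol–arene cross-coupling.
- Supporting disconnections: two O–benzyl ethers on apigenin (7- and 4'-OH) and one O–CO2Bn carbonate on naringenin 7-OH (it deactivates ring A); all three fall in one hydrogenolysis.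
- Order: protect each partner (one step each), electro-couple, deprotect globally.

Locants: unprimed and primed belong to the naringenin unit, double- and triple-primed to the apigenin unit.
Assumption: (2S)-naringenin is bought as the single (S) enantiomer and its ee is checked by chiral HPLC before use.

**Step 1**
Reactants: 1 apigenin
Product: 2 7,4'-di-O-benzylapigenin [7-benzyloxy-2-(4-benzyloxyphenyl)-5-hydroxy-4H-chromen-4-one]
Conditions: BnBr (2.2 equiv), K2CO3 (2.5 equiv), DMF, 60 °C, 6 h
Reagents that add atoms: benzyl bromide, BrCc1ccccc1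
Why: Williamson etherification; K2CO3 ionises the acidic 7-OH and 4'-OH, while the 5-OH is locked in a hydrogen bond to the C4 carbonyl and stays free, and no stereocenter is involved.

**Step 2**
Reactants: 3 (2S)-naringenin
Product: 4 (2S)-naringenin 7-O-benzyl carbonate [benzyl (2S)-5-hydroxy-2-(4-hydroxyphenyl)-4-oxochroman-7-yl carbonate]
Conditions: CbzCl (1.15 equiv), NaHCO3 (2 equiv), THF/H2O (2:1), 0 °C, 2 h
Reagents that add atoms: benzyl chloroformate, O=C(Cl)OCc1ccccc1
Why: Schotten–Baumann acylation; at about pH 8 only the vinylogous-acid 7-OH (pKa about 7.5) is ionised, so it is capped selectively over the 4'-OH (pKa about 10) and the chelated 5-OH, and the cold, weakly basic medium does not open the pyranone ring, so C2 stays (S).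

**Step 3**
Reactants: 2 7,4'-di-O-benzylapigenin (3 equiv, excess recovered); 4 (2S)-naringenin 7-O-benzyl carbonate (limiting)
Product: 7 (2S)-7-O-(benzyloxycarbonyl)naringenin-(3'→6'')-7'',4'''-di-O-benzylapigenin, via phenoxyl radical 5 (not isolated), via dienone adduct 6 (not isolated)
Conditions: undivided cell, boron-doped diamond anode, Pt cathode, 5 mA cm−2, 2.2 F mol−1 (on 4), Bu3MeN+ MeOSO3− (0.1 M), HFIP/CH2Cl2 (4:1), 40 °C
Reagents that add atoms: none
Why: Proposed new method: anodic oxidation in HFIP takes an electron and a proton from the only unchelated, unacylated phenol present (the tyrosine-like 4'-OH of 4) to give the HFIP-solvated phenoxyl radical 5 with spin density at C3'; the most nucleophilic arene in the cell, the 5-hydroxy-7-benzyloxy ring A of 2, is expected to attack that carbon through C6'', the position ortho to its free chelated 5''-OH where such flavones take up electrophiles, and loss of a second electron and proton gives dienone 6, which tautomerises to biaryl 7; the carbonate makes ring A of 4 a poor competing nucleophile, the twisted product resists further oxidation, HFIP reduction to H2 at Pt spares the carbonyl groups, and the base-free medium leaves C2 as (S); the closest known reaction type is the anodic dehydrogenative phenol–arene cross-coupling of simple p-alkylphenols with alkoxyarenes at boron-doped diamond in HFIP, not yet shown for flavonoid partners.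

**Step 4**
Reactants: 7 (2S)-7-O-(benzyloxycarbonyl)naringenin-(3'→6'')-7'',4'''-di-O-benzylapigenin
Product: 9 (2S)-2,3-dihydrorobustaflavone [(2S)-naringenin-(3'→6'')-apigenin; target CNP0277421.1], via aryl hydrogen carbonate 8 (not isolated)
Conditions: H2 (1 atm), 10% Pd/C, THF/MeOH (1:1), rt, 3 h
Reagents that add atoms: none
Why: Catalytic hydrogenolysis cleaves the two benzyl ethers and the benzyl carbonate, whose hydrogen carbonate 8 loses CO2 spontaneously; at 1 atm and room temperature the flavone C2''=C3'' bond, both ketones and the flavanone C2–O1 bond react far more slowly than O-benzyl groups, and the neutral medium leaves the (2S) centre untouched.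

**Compound list**
1 | apigenin | O=c1cc(-c2ccc(O)cc2)oc2cc(O)cc(O)c12 | starting material
2 | 7,4'-di-O-benzylapigenin | O=c1cc(-c2ccc(OCc3ccccc3)cc2)oc2cc(OCc3ccccc3)cc(O)c12 | intermediate
3 | (2S)-naringenin | O=C1C[C@@H](c2ccc(O)cc2)Oc2cc(O)cc(O)c21 | starting material
4 | (2S)-naringenin 7-O-benzyl carbonate | O=C1C[C@@H](c2ccc(O)cc2)Oc2cc(OC(=O)OCc3ccccc3)cc(O)c21 | intermediate
5 | 4'-phenoxyl radical of 4 (not isolated) | O=C1C[C@@H](c2ccc([O])cc2)Oc2cc(OC(=O)OCc3ccccc3)cc(O)c21 | intermediate
6 | dienone adduct: ring B as 6-(flavon-6-yl)cyclohexa-2,4-dien-1-one, new sp3 carbon undefined (not isolated) | O=C1C[C@@H](C2=CC(c3c(OCc4ccccc4)cc4oc(-c5ccc(OCc6ccccc6)cc5)cc(=O)c4c3O)C(=O)C=C2)Oc2cc(OC(=O)OCc3ccccc3)cc(O)c21 | intermediate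
7 | (2S)-7-O-(benzyloxycarbonyl)naringenin-(3'→6'')-7'',4'''-di-O-benzylapigenin | O=C1C[C@@H](c2ccc(O)c(-c3c(OCc4ccccc4)cc4oc(-c5ccc(OCc6ccccc6)cc5)cc(=O)c4c3O)c2)Oc2cc(OC(=O)OCc3ccccc3)cc(O)c21 | intermediate
8 | 7-O-carboxy (aryl hydrogen carbonate) derivative of the target (not isolated) | O=C1C[C@@H](c2ccc(O)c(-c3c(O)cc4oc(-c5ccc(O)cc5)cc(=O)c4c3O)c2)Oc2cc(OC(=O)O)cc(O)c21 | intermediate
9 | (2S)-2,3-dihydrorobustaflavone, 6-{5-[(2S)-5,7-dihydroxy-4-oxochroman-2-yl]-2-hydroxyphenyl}-5,7-dihydroxy-2-(4-hydroxyphenyl)-4H-chromen-4-one | O=C1C[C@@H](c2ccc(O)c(-c3c(O)cc4oc(-c5ccc(O)cc5)cc(=O)c4c3O)c2)Oc2cc(O)cc(O)c21 | target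

**Step count**
Total steps: 4. Longest linear sequence: 3 (1 → 2 → 7 → 9, or 3 → 4 → 7 → 9).

**Three steps most likely to fail**

Step 3 (new anodic cross-coupling). Risks:
- attack through C8'' instead of C6'';
- oxidation of 2 instead of 4;
- homo-coupling of 4;
- over-oxidation of the 4'-phenoxyl to a quinone methide, which would erode C2.

Fallback with known chemistry (Suzuki–Miyaura coupling of a 6-iodoflavone with a 3'-arylboronate, the established way to this biflavonoid linkage). It sets out from 2 and comes back to the route at 9. Compound 2 is iodinated ortho to its free 5-OH with BnMe3N+ ICl2−/CaCO3 in CH2Cl2–MeOH to give 6-iodo-7,4'-di-O-benzylapigenin F1. Purchased (2S)-hesperetin F2 brings a 3'-OH as the handle on ring B. Its most acidic 7-OH is benzylated under neutral Mitsunobu conditions (BnOH, PPh3, DIAD, THF, 0 °C) to (2S)-7-O-benzylhesperetin F3. The only remaining unchelated phenol is triflated (PhNTf2, Et3N, CH2Cl2, 0 °C) to (2S)-7-O-benzylhesperetin 3'-O-triflate F4. Miyaura borylation (B2pin2, PdCl2(dppf), KOAc, dioxane, 80 °C) gives (2S)-7-O-benzyl-3'-deoxy-3'-(pinacolboryl)hesperetin F5. Coupling of F5 with F1 (Pd(OAc)2/SPhos, K3PO4, toluene/H2O, 60 °C, ee monitored) gives (2S)-7-O-benzyl-4'-O-methylnaringenin-(3'→6'')-7'',4'''-di-O-benzylapigenin F6. BBr3 (CH2Cl2, −78 to 0 °C) then removes the three benzyl groups and the methyl group to give 9.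

Step 2 (selective 7-O-carbonate without racemisation). Risks: 4'-O- or bis-acylation, hydrolysis of the activated carbonate, and residual nucleophilicity of ring A in step 3.

Fallback: block ring A instead of deactivating it. It sets out from 3 and comes back at 9. NBS (2.05 equiv, DMF, 0 °C, no base) brominates only the more reactive ring A to give (2S)-6,8-dibromonaringenin F7, which has no free C–H on ring A. F7 is electrolysed with 2 exactly as in step 3 to give (2S)-6,8-dibromonaringenin-(3'→6'')-7'',4'''-di-O-benzylapigenin F8. Hydrogenolysis (H2, 10% Pd/C, NaOAc, THF/MeOH, rt) removes both benzyl groups and both bromine atoms to give 9.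

Step 4 (global hydrogenolysis). Risks: reduction of the flavone C2''=C3'' bond, hydrogenolysis of the benzylic C2–O1 bond of the flavanone, and poor solubility of partly deprotected material.

Fallback: replace reductive cleavage by non-reductive Lewis-acid benzyl transfer. It sets out from 7 and comes back at 9, with no new compound. BCl3 with pentamethylbenzene as cation scavenger (CH2Cl2, −78 °C) cleaves the two benzyl ethers and the O-benzyl bond of the carbonate, and the carbonic acid loses CO2 on aqueous work-up.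

**Further compounds**
F1 | step 3 | 6-iodo-7,4'-di-O-benzylapigenin | O=c1cc(-c2ccc(OCc3ccccc3)cc2)oc2cc(OCc3ccccc3)c(I)c(O)c12
F2 | step 3 | (2S)-hesperetin | O=C1C[C@@H](c2ccc(OC)c(O)c2)Oc2cc(O)cc(O)c21
F3 | step 3 | (2S)-7-O-benzylhesperetin | O=C1C[C@@H](c2ccc(OC)c(O)c2)Oc2cc(OCc3ccccc3)cc(O)c21
F4 | step 3 | (2S)-7-O-benzylhesperetin 3'-O-triflate | O=C1C[C@@H](c2ccc(OC)c(OS(=O)(=O)C(F)(F)F)c2)Oc2cc(OCc3ccccc3)cc(O)c21
F5 | step 3 | (2S)-7-O-benzyl-3'-deoxy-3'-(pinacolboryl)hesperetin | O=C1C[C@@H](c2ccc(OC)c(B3OC(C)(C)C(C)(C)O3)c2)Oc2cc(OCc3ccccc3)cc(O)c21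
F6 | step 3 | (2S)-7-O-benzyl-4'-O-methylnaringenin-(3'→6'')-7'',4'''-di-O-benzylapigenin | O=C1C[C@@H](c2ccc(OC)c(-c3c(OCc4ccccc4)cc4oc(-c5ccc(OCc6ccccc6)cc5)cc(=O)c4c3O)c2)Oc2cc(OCc3ccccc3)cc(O)c21
F7 | step 2 | (2S)-6,8-dibromonaringenin | O=C1C[C@@H](c2ccc(O)cc2)Oc2c(Br)c(O)c(Br)c(O)c21
F8 | step 2 | (2S)-6,8-dibromonaringenin-(3'→6'')-7'',4'''-di-O-benzylapigenin | O=C1C[C@@H](c2ccc(O)c(-c3c(OCc4ccccc4)cc4oc(-c5ccc(OCc6ccccc6)cc5)cc(=O)c4c3O)c2)Oc2c(Br)c(O)c(Br)c(O)c21
F0 | step 4 | none | none
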